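## Retrosynthetic overview

1. Target ⇐ its hepta-O-benzyl ether; neutral hydrogenolysis comes last, so the kinetically set cis C-3 centre never meets base.
2. The cis hepta-benzyl ether ⇐ its 2,3-trans epimer by enolisation and face-selective kinetic protonation (C-3 is the last stereocentre set, anti to the C-2 aryl).
3. Key disconnection C-3 (unit 1, eriodictyol-type) – C-8 (unit 2, naringenin-type): the enolonium (polarity-reversed enolate) of a complete (2R)-flavanone attacks nothing but is attacked by the unfunctionalised C-8–H position of a complete (2S)-flavanone.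
4. Both flavanones ⇐ one chromone plus two arylboronic acids, by Rh-catalysed asymmetric 1,4-addition with antipodal ligands (sets both C-2 centres).
5. Ring order: rings A and C of both units come ready-made in 5,7-dihydroxychromone; the B rings are attached, then the two units are joined; no ring is built de novo.

Assumption 1: the SMILES is read as (2R,3R) in unit 1, i.e. 2,3-cis (both aryl groups on the same face of ring C), and (2S) in unit 2; rotamers about the C-3/C-8 bond are taken as interconverting.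
Assumption 2: the (R)-biaryl bisphosphine is taken to give the (2R)-flavanone (same enantioface as Rh/(R)-BINAP additions to cyclohexenone); this is checked by CD against natural (2S)-flavanones, and the ligand antipodes of steps 2 and 3 are exchanged if the sense is opposite.

## Route

Step 1
Reactants: 1 5,7-dihydroxy-4H-chromen-4-one
Product: 2 5,7-bis(benzyloxy)-4H-chromen-4-one
Conditions: BnBr (2.6 equiv), K2CO3 (3 equiv), DMF, 70 °C, 12 h
Reagents that add atoms: benzyl bromide, BrCc1ccccc1
Why: Williamson ether synthesis; warm K2CO3/DMF also alkylates the hydrogen-bonded 5-OH, and no stereocentre is present.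

Step 2
Reactants: 2 5,7-bis(benzyloxy)-4H-chromen-4-one; 3 3,4-bis(benzyloxy)phenylboronic acid
Product: 4 (2R)-5,7-bis(benzyloxy)-2-[3,4-bis(benzyloxy)phenyl]chroman-4-one
Conditions: [Rh(OH)(cod)]2 (1.5 mol %; cod = 1,5-cyclooctadiene), (R)-MeO-F12-BIPHEP (3.3 mol %), 3 (2.5 equiv), CH2Cl2/H2O 10:1, 25 °C, 3 h
Reagents that add atoms: none
Why: Rh-catalysed asymmetric 1,4-addition of an arylboronic acid to a chromone (Hayashi–Miyaura type, with the electron-poor bisphosphine that chromones need): aryl–Rh inserts into one enantioface of C2=C3 and the Rh enolate is protonated, setting C-2 as R.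

Step 3
Reactants: 2 5,7-bis(benzyloxy)-4H-chromen-4-one; 5 4-(benzyloxy)phenylboronic acid
Product: 6 (2S)-5,7-bis(benzyloxy)-2-[4-(benzyloxy)phenyl]chroman-4-one
Conditions: [Rh(OH)(cod)]2 (1.5 mol %), (S)-MeO-F12-BIPHEP (3.3 mol %), 5 (2.5 equiv), CH2Cl2/H2O 10:1, 25 °C, 3 h
Reagents that add atoms: none
Why: the same Rh-catalysed asymmetric 1,4-addition with the antipodal ligand delivers the aryl group to the other enantioface and sets C-2 as S.

Step 4
Reactants: 4 (2R)-5,7-bis(benzyloxy)-2-[3,4-bis(benzyloxy)phenyl]chroman-4-one; 6 (2S)-5,7-bis(benzyloxy)-2-[4-(benzyloxy)phenyl]chroman-4-one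
Product: 9 (2R,3S)-5,7-bis(benzyloxy)-2-[3,4-bis(benzyloxy)phenyl]-3-{(2S)-5,7-bis(benzyloxy)-2-[4-(benzyloxy)phenyl]-4-oxochroman-8-yl}chroman-4-one (2,3-trans), via trimethylsilyl enol ether 7 (not isolated), via O-iodanyl enolonium 8 (not isolated)
Conditions: (a) 4, TMSOTf (1.1 equiv), Et3N (1.2 equiv), CH2Cl2, 0 °C, 30 min; (b) cannulated into PhI(OH)OTs (1.0 equiv), BF3·OEt2 (2.0 equiv), CH2Cl2, −78 °C, 2 min; (c) 6 (1.5 equiv) in CH2Cl2, −78 → −40 °C, 1 h; aq NaHCO3
Reagents that add atoms: none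
Why: Proposed new method: the BF3-activated trivalent iodine reagent PhI(OH)OTs converts the silyl enol ether into an O-bound enolonium whose C-3 is attacked at −78 °C, in an SN2'-type Friedel–Crafts step, by C-8 of 6 (the less hindered doubly alkoxy-activated position, as in 8-selective halogenation of 5,7-dialkoxyflavonoids and 4→8 couplings of benzylated flavan-3-ols), with loss of PhI and TsOH; the closest known reaction is the Koser-reagent/BF3 enolonium α-arylation of ketone silyl enol ethers with indoles, pyrroles and alkoxyarenes; the arene should enter anti to the C-2 aryl (2,3-trans), but C-3 is reset in step 5 and both C-2 centres are untouched.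

Step 5
Reactants: 9 (2R,3S)-5,7-bis(benzyloxy)-2-[3,4-bis(benzyloxy)phenyl]-3-{(2S)-5,7-bis(benzyloxy)-2-[4-(benzyloxy)phenyl]-4-oxochroman-8-yl}chroman-4-one
Product: 11 (2R,3R)-5,7-bis(benzyloxy)-2-[3,4-bis(benzyloxy)phenyl]-3-{(2S)-5,7-bis(benzyloxy)-2-[4-(benzyloxy)phenyl]-4-oxochroman-8-yl}chroman-4-one (2,3-cis), via bis(trimethylsilyl enol ether) 10 (not isolated)
Conditions: (a) TMSOTf (3 equiv), Et3N (4 equiv), CH2Cl2, 0 °C → 23 °C, 3 h; volatiles removed, toluene, Et3NH·OTf filtered off under Ar; (b) SnCl4 (20 mol %), (R)-BINOL monomethyl ether (22 mol %), 2,6-dimethylphenol (2.4 equiv, slow addition), toluene, −78 °C; cold aq NaHCO3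
Reagents that add atoms: none
Why: soft enolisation erases C-3, and the silyl enol ether, whose C-2 aryl sits pseudo-axial to avoid A(1,2) strain with the C-3 aryl, is protonated at C-3 from the opposite face by the bulky Lewis acid-assisted Brønsted acid (Yamamoto kinetic protonation of α-aryl ketone silyl enol ethers; the (R)-BINOL acid is expected to be matched, since it gives (S)-2-arylcyclohexanones, the same spatial sense), giving the 2,3-cis (3R) ketone while the enol ether of unit 2 simply returns to its ketone.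

Step 6
Reactants: 11 (2R,3R)-5,7-bis(benzyloxy)-2-[3,4-bis(benzyloxy)phenyl]-3-{(2S)-5,7-bis(benzyloxy)-2-[4-(benzyloxy)phenyl]-4-oxochroman-8-yl}chroman-4-one
Product: 12 (2R,3R)-2-(3,4-dihydroxyphenyl)-5,7-dihydroxy-3-[(2S)-5,7-dihydroxy-2-(4-hydroxyphenyl)-4-oxochroman-8-yl]chroman-4-one
Conditions: H2 (1 atm), Pd(OH)2/C (20 wt %), THF/MeOH 1:1, 23 °C, 4 h; filtration, reversed-phase chromatography (0.1 % HCO2H)
Reagents that add atoms: none
Why: hydrogenolysis of the seven benzyl ethers under neutral conditions leaves the aryl ketones, the C-2–O bonds and the epimerisable cis C-3 centre untouched.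

## Compound list

1 | 5,7-dihydroxy-4H-chromen-4-one | O=c1ccoc2cc(O)cc(O)c12 | starting material
2 | 5,7-bis(benzyloxy)-4H-chromen-4-one | O=c1ccoc2cc(OCc3ccccc3)cc(OCc3ccccc3)c12 | intermediate
3 | 3,4-bis(benzyloxy)phenylboronic acid | OB(O)c1ccc(OCc2ccccc2)c(OCc2ccccc2)c1 | starting material
4 | (2R)-5,7-bis(benzyloxy)-2-[3,4-bis(benzyloxy)phenyl]chroman-4-one | O=C1C[C@H](c2ccc(OCc3ccccc3)c(OCc3ccccc3)c2)Oc2cc(OCc3ccccc3)cc(OCc3ccccc3)c12 | intermediate
5 | 4-(benzyloxy)phenylboronic acid | OB(O)c1ccc(OCc2ccccc2)cc1 | starting material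
6 | (2S)-5,7-bis(benzyloxy)-2-[4-(benzyloxy)phenyl]chroman-4-one | O=C1C[C@@H](c2ccc(OCc3ccccc3)cc2)Oc2cc(OCc3ccccc3)cc(OCc3ccccc3)c12 | intermediate
7 | (2R)-5,7-bis(benzyloxy)-2-[3,4-bis(benzyloxy)phenyl]-4-(trimethylsilyloxy)-2H-chromene (not isolated) | C[Si](C)(C)OC1=C[C@H](c2ccc(OCc3ccccc3)c(OCc3ccccc3)c2)Oc2cc(OCc3ccccc3)cc(OCc3ccccc3)c12 | intermediate
8 | {[(2R)-5,7-bis(benzyloxy)-2-[3,4-bis(benzyloxy)phenyl]-2H-chromen-4-yl]oxy}(phenyl)iodanyl 4-methylbenzenesulfonate, the O-bound enolonium (not isolated) | Cc1ccc(cc1)S(=O)(=O)O[I](c1ccccc1)OC1=C[C@H](c2ccc(OCc3ccccc3)c(OCc3ccccc3)c2)Oc2cc(OCc3ccccc3)cc(OCc3ccccc3)c12 | intermediate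
9 | (2R,3S)-5,7-bis(benzyloxy)-2-[3,4-bis(benzyloxy)phenyl]-3-{(2S)-5,7-bis(benzyloxy)-2-[4-(benzyloxy)phenyl]-4-oxochroman-8-yl}chroman-4-one (2,3-trans) | O=C1C[C@@H](c2ccc(OCc3ccccc3)cc2)Oc2c1c(OCc3ccccc3)cc(OCc3ccccc3)c2[C@@H]1C(=O)c2c(OCc3ccccc3)cc(OCc3ccccc3)cc2O[C@H]1c1ccc(OCc3ccccc3)c(OCc3ccccc3)c1 | intermediate
10 | bis(trimethylsilyl enol ether) of 9: a 4-(trimethylsilyloxy)-2H-chromene in both units, C-3 of unit 1 sp2; both C-2 centres as in 9 (the label at C-2 of unit 1 becomes S by priority change only) (not isolated) | C[Si](C)(C)OC1=C[C@@H](c2ccc(OCc3ccccc3)cc2)Oc2c1c(OCc3ccccc3)cc(OCc3ccccc3)c2C1=C(O[Si](C)(C)C)c2c(OCc3ccccc3)cc(OCc3ccccc3)cc2O[C@H]1c1ccc(OCc3ccccc3)c(OCc3ccccc3)c1 | intermediate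
11 | (2R,3R)-5,7-bis(benzyloxy)-2-[3,4-bis(benzyloxy)phenyl]-3-{(2S)-5,7-bis(benzyloxy)-2-[4-(benzyloxy)phenyl]-4-oxochroman-8-yl}chroman-4-one (2,3-cis) | O=C1C[C@@H](c2ccc(OCc3ccccc3)cc2)Oc2c1c(OCc3ccccc3)cc(OCc3ccccc3)c2[C@H]1C(=O)c2c(OCc3ccccc3)cc(OCc3ccccc3)cc2O[C@H]1c1ccc(OCc3ccccc3)c(OCc3ccccc3)c1 | intermediate
12 | (2R,3R)-2-(3,4-dihydroxyphenyl)-5,7-dihydroxy-3-[(2S)-5,7-dihydroxy-2-(4-hydroxyphenyl)-4-oxochroman-8-yl]chroman-4-one (2,3-cis) | O=C1C[C@@H](c2ccc(O)cc2)Oc2c1c(O)cc(O)c2[C@H]1C(=O)c2c(O)cc(O)cc2O[C@H]1c1ccc(O)c(O)c1 | target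

## Step count and risks

Total step count: 6. Longest linear sequence: 5 steps (1 → 2 → 4 → 9 → 11 → 12).

**Step 4 (key coupling).** Four things can go wrong:
- the electron-rich C-2 aryl of the enolonium can shift to C-3 (the known flavanone → isoflavone rearrangement under trivalent iodine);
- loss of H-2 gives the flavone;
- the acyl-deactivated ring A of 6 may be too weak a nucleophile;
- attack may occur at C-6 instead of C-8.

Fallback: it sets out from compound 4 (through its enol ether 7) and compound 6 and comes back at compound 9. The enol ether 7 is brominated with NBS in THF at −78 °C to (2S,3S)-3-bromo-5,7-bis(benzyloxy)-2-[3,4-bis(benzyloxy)phenyl]chroman-4-one F1. F1 and 6 (2 equiv) are then irradiated with blue LEDs in MeCN with fac-Ir(ppy)3 (1 mol %) and NaHCO3. Single-electron reduction of the C–Br bond gives the electrophilic α-keto radical, which adds to C-8 of 6; oxidation of the cyclohexadienyl radical and loss of a proton give 9. No cation is formed at C-3, so the aryl shift is shut off.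

**Step 5 (cis-selective protonation).** The hindered C-3–H may enolise slowly, the facial selectivity may be incomplete, and TMSOTf could ionise the p-alkoxybenzylic C-2–O bonds if the amine is not kept in excess. The cis isomer is recognised by a small J(H-2,H-3), against about 12 Hz for trans.

Fallback: it sets out from compound 9 and comes back at compound 11. A dynamic kinetic transfer hydrogenation with RuCl(p-cymene)[(R,R)-TsDPEN], HCO2H/Et3N and catalytic DBU in EtOAc at 40 °C epimerises C-3 and reduces only the epimer that can take hydride anti to the C-3 aryl. This gives the all-cis (2R,3S,4R)-5,7-bis(benzyloxy)-2-[3,4-bis(benzyloxy)phenyl]-3-{(2S)-5,7-bis(benzyloxy)-2-[4-(benzyloxy)phenyl]-4-hydroxychroman-8-yl}chroman-4-ol F2 (the carbinol of unit 2 is a mixture and immaterial). Dess–Martin periodinane with NaHCO3 in CH2Cl2 at 0 °C then reoxidises both carbinols without touching C-3 and gives 11.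

**Step 6 (global debenzylation).** Seven benzyl ethers must go without hydrogenolysis of the benzylic C-2–O bonds, reduction of the ketones, or epimerisation of C-3 in the free polyphenol.

Fallback: it sets out from compound 11 and comes back at compound 12. The benzyl ethers are cleaved with BCl3 and pentamethylbenzene as cation scavenger in CH2Cl2 at −78 °C, followed by a cold MeOH quench. This is a Lewis-acid dealkylation in place of hydrogenolysis and makes no compound outside the list (F0).

## Further compounds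

F1 | step 4 | (2S,3S)-3-bromo-5,7-bis(benzyloxy)-2-[3,4-bis(benzyloxy)phenyl]chroman-4-one (2,3-trans) | Br[C@@H]1C(=O)c2c(OCc3ccccc3)cc(OCc3ccccc3)cc2O[C@H]1c1ccc(OCc3ccccc3)c(OCc3ccccc3)c1
F2 | step 5 | (2R,3S,4R)-5,7-bis(benzyloxy)-2-[3,4-bis(benzyloxy)phenyl]-3-{(2S)-5,7-bis(benzyloxy)-2-[4-(benzyloxy)phenyl]-4-hydroxychroman-8-yl}chroman-4-ol (all-cis in unit 1; C-4 of unit 2 undefined) | OC1C[C@@H](c2ccc(OCc3ccccc3)cc2)Oc2c1c(OCc3ccccc3)cc(OCc3ccccc3)c2[C@H]1[C@@H](O)c2c(OCc3ccccc3)cc(OCc3ccccc3)cc2O[C@H]1c1ccc(OCc3ccccc3)c(OCc3ccccc3)c1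
F0 | step 6 | none | none
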